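**Plan**

- Retrosynthesis first removes the chain-flanking oxygens of both quinone rings (Thiele–Winter acetoxylation and Teuber oxidation in reverse) and the single O-methyl of ring A, which uncovers a symmetric bis(2-methylresorcinol).
- This core is then cut at the two benzylic bonds of the tridecane tether, C1–C2 and C12–C13, into two molecules of one 3,5-dioxygenated 4-methylbenzyl bromide and an eleven-carbon 1,11-dimetallated chain.
- The enabling feature: rings A and B share one skeleton, a C-methyl carbon flanked by two oxygen-bearing carbons and para to the chain-bearing carbon, so the aryl groups on C1 and C13 are identical until one of four equivalent hydroxyls is methylated.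
- Forward, the benzyl bromide comes from 3,5-dihydroxy-4-methylbenzoic acid (three steps) and the di-Grignard from 1,11-dibromoundecane. One copper-catalysed double coupling joins the chain; no ring is formed anywhere, both six-membered rings coming from the aromatic acid.
- After the coupling: debenzylation, mono-O-methylation, Teuber oxidation, double Thiele–Winter acetoxylation, then deacetylation and air oxidation.
- Stereochemistry: the target has no stereocentre and no stereogenic double bond, so nothing has to be set.

Key step: step 5

Remark: the target is taken as the 2-hydroxy-1,4-quinone tautomers drawn in its SMILES; ring A is the methoxylated ring, ring B the dihydroxy ring, and the tether is numbered C1 (on ring A) to C13 (on ring B).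

**Route**

Step 1
Reactants: 1 3,5-dihydroxy-4-methylbenzoic acid; 2 benzyl bromide
Product: 3 benzyl 3,5-bis(benzyloxy)-4-methylbenzoate
Conditions: BnBr (3.3 equiv), K2CO3, DMF, 60 °C
Reagents that add atoms: benzyl bromide (compound 2), BrCc1ccccc1
Why: Williamson O-alkylation of the two phenoxides and SN2 esterification of the carboxylate by benzyl bromide under K2CO3/DMF cap all three acidic sites in one operation, as is standard for dihydroxybenzoic acids.

Step 2
Reactants: 3 benzyl 3,5-bis(benzyloxy)-4-methylbenzoate
Product: 4 [3,5-bis(benzyloxy)-4-methylphenyl]methanol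
Conditions: LiAlH4, THF, 0 °C to rt
Reagents that add atoms: none
Why: LiAlH4 reduction of the ester should deliver the primary benzylic alcohol, the aryl benzyl ethers being inert to hydride and the cleaved benzyl alcohol being removed on chromatography.

Step 3
Reactants: 4 [3,5-bis(benzyloxy)-4-methylphenyl]methanol
Product: 5 1,3-bis(benzyloxy)-5-(bromomethyl)-2-methylbenzene (3,5-bis(benzyloxy)-4-methylbenzyl bromide)
Conditions: CBr4, PPh3, CH2Cl2, 0 °C to rt
Reagents that add atoms: carbon tetrabromide, BrC(Br)(Br)Br
Why: Appel bromination through the alkoxyphosphonium bromide converts the primary benzylic alcohol into the bromide under neutral conditions that leave the benzyl ethers untouched, as is routine for 3,5-dialkoxybenzyl alcohols.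

Step 4
Reactants: 6 1,11-dibromoundecane
Product: 7 undecane-1,11-diylbis(magnesium bromide), kept as a titrated THF solution
Conditions: Mg turnings (excess, I2-activated), THF, slow addition of dilute 6, 35–40 °C
Reagents that add atoms: magnesium, [Mg]
Why: Grignard formation by oxidative insertion of magnesium into both primary C–Br bonds is well established for long α,ω-dibromides, slow addition of dilute 6 to excess activated metal keeping Wurtz chain doubling low and the eleven-carbon spacer excluding cyclisation.

Step 5
Reactants: 5 3,5-bis(benzyloxy)-4-methylbenzyl bromide (2.2 equiv); 7 undecane-1,11-diylbis(magnesium bromide) (1.0 equiv)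
Product: 8 1,13-bis[3,5-bis(benzyloxy)-4-methylphenyl]tridecane
Conditions: Li2CuCl4 (5 mol %, two portions), THF, −40 °C to 0 °C, slow addition of 5 to 7
Reagents that add atoms: none
Why: The Grignard termini reduce and transmetalate Li2CuCl4 (divalent copper) to a monovalent alkylcopper (magnesium cuprate) species, which attacks the benzylic C–Br bond of 5 by SN2-type oxidative addition to a transient trivalent copper intermediate and releases the sp3–sp3 bond by reductive elimination, the copper passing on to the next C–Mg bond; the cycle runs once at each end of 7. The closest known reaction type is the Kochi copper-catalysed coupling of primary alkyl Grignard reagents with alkyl and benzylic halides, the standard way from 3,5-dialkoxybenzyl halides to 5-alkylresorcinol ethers. No ring is closed and no stereocentre is formed. The selectivity needed is cross-coupling over Wurtz homocoupling (bibenzyl after bromine–magnesium exchange) together with complete reaction at both termini: slow addition of 5 keeps the alkylmetal in excess over free bromide for most of the reaction, the cold copper-catalysed path should outrun halogen–metal exchange, and the slight overall excess of 5 caps both ends. Bromide 5 offers the nucleophile only its benzylic C–Br bond, since the aryl benzyl ethers and the C-methyl group are neither acidic nor electrophilic toward RMgBr and the meta-placed oxygens leave the benzylic carbon unhindered. Mono-coupled material (the dodecylarene after quench) and surplus 5 differ enough from 8 in polarity and size to be removed by chromatography or crystallisation.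

Step 6
Reactants: 8 1,13-bis[3,5-bis(benzyloxy)-4-methylphenyl]tridecane
Product: 9 5,5'-(tridecane-1,13-diyl)bis(2-methylbenzene-1,3-diol)
Conditions: H2 (1 atm), 10% Pd/C, EtOAc/MeOH, rt
Reagents that add atoms: none
Why: Catalytic hydrogenolysis of the four benzylic C–O bonds over palladium frees the phenols with loss of toluene, and the saturated chain and the arene rings offer nothing else to reduce.

Step 7
Reactants: 9 5,5'-(tridecane-1,13-diyl)bis(2-methylbenzene-1,3-diol)
Product: 10 5-[13-(3-hydroxy-5-methoxy-4-methylphenyl)tridecyl]-2-methylbenzene-1,3-diol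
Conditions: MeI (0.8 equiv), K2CO3, acetone, reflux; chromatography, recovered 9 recycled
Reagents that add atoms: iodomethane, CI
Why: Williamson O-methylation with a deficit of MeI meets four symmetry-equivalent hydroxyls, so the mono-ether is a single constitutional isomer whose share is set only by statistics and which should separate by polarity from unreacted 9 and from more highly methylated material.

Step 8
Reactants: 10 5-[13-(3-hydroxy-5-methoxy-4-methylphenyl)tridecyl]-2-methylbenzene-1,3-diol
Product: 11 2-hydroxy-6-[13-(5-methoxy-4-methyl-3,6-dioxocyclohexa-1,4-dien-1-yl)tridecyl]-3-methylcyclohexa-2,5-diene-1,4-dione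
Conditions: ON(SO3K)2 (5 equiv), KH2PO4, H2O/acetone, rt
Reagents that add atoms: dipotassium nitrosodisulfonate (Fremy's salt), [K+].[K+].[O]N(S(=O)(=O)[O-])S(=O)(=O)[O-]
Why: Teuber oxidation with the nitrosodisulfonate radical turns each phenol into a para-quinone by hydrogen abstraction, radical coupling at the free para carbon (the ring CH next to the chain) and loss of imidodisulfonate, the methoxyl of ring A and the second hydroxyl of ring B being carried through as 2-methoxy- and 2-hydroxyquinone substituents, as known for 5-alkylresorcinols and their monomethyl ethers.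

Step 9
Reactants: 11 2-hydroxy-6-[13-(5-methoxy-4-methyl-3,6-dioxocyclohexa-1,4-dien-1-yl)tridecyl]-3-methylcyclohexa-2,5-diene-1,4-dione
Product: 12 3-[13-(2,3,5,6-tetraacetoxy-4-methylphenyl)tridecyl]-5-methoxy-6-methylbenzene-1,2,4-triyl triacetate
Conditions: Ac2O, H2SO4 (cat.), rt to 45 °C
Reagents that add atoms: acetic anhydride, CC(=O)OC(C)=O
Why: Thiele–Winter acetoxylation adds acetate in acid-catalysed conjugate fashion to the single unsubstituted ring carbon of each quinone and traps the resulting hydroquinone (and the ring B hydroxyl) as acetates, a reaction precedented on trisubstituted hydroxy- and methoxy-methylbenzoquinones, so only the rate and not the regiochemistry is in question.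

Step 10
Reactants: 12 3-[13-(2,3,5,6-tetraacetoxy-4-methylphenyl)tridecyl]-5-methoxy-6-methylbenzene-1,2,4-triyl triacetate
Product: 14 2,5-dihydroxy-3-methyl-6-[13-(2-hydroxy-5-methoxy-4-methyl-3,6-dioxocyclohexa-1,4-dien-1-yl)tridecyl]cyclohexa-2,5-diene-1,4-dione (the target), via heptaphenol 13 (not isolated)
Conditions: HCl (cat.), degassed MeOH, reflux, Ar; evaporate; then air, EtOAc/aq. NaH2PO4–Na2HPO4 (pH 7), rt
Reagents that add atoms: none
Why: Acid-catalysed transesterification removes all seven aryl acetates at the hydroquinone oxidation level, where the aryl methyl ether is inert, and the hydroxyhydroquinones so formed autoxidise readily to the 2-hydroxy-1,4-quinone tautomers, the oxidation being run only after the acidic methanol is gone so that the hydroxyquinones cannot be O-methylated.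

**Compound list**

1 | 3,5-dihydroxy-4-methylbenzoic acid | Cc1c(O)cc(cc1O)C(=O)O | starting material
2 | benzyl bromide | BrCc1ccccc1 | starting material
3 | benzyl 3,5-bis(benzyloxy)-4-methylbenzoate | Cc1c(OCc2ccccc2)cc(cc1OCc1ccccc1)C(=O)OCc1ccccc1 | intermediate
4 | [3,5-bis(benzyloxy)-4-methylphenyl]methanol | Cc1c(OCc2ccccc2)cc(CO)cc1OCc1ccccc1 | intermediate
5 | 1,3-bis(benzyloxy)-5-(bromomethyl)-2-methylbenzene | Cc1c(OCc2ccccc2)cc(CBr)cc1OCc1ccccc1 | intermediate
6 | 1,11-dibromoundecane | BrCCCCCCCCCCCBr | starting material
7 | undecane-1,11-diylbis(magnesium bromide) | Br[Mg]CCCCCCCCCCC[Mg]Br | intermediate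
8 | 1,13-bis[3,5-bis(benzyloxy)-4-methylphenyl]tridecane | Cc1c(OCc2ccccc2)cc(CCCCCCCCCCCCCc2cc(OCc3ccccc3)c(C)c(OCc3ccccc3)c2)cc1OCc1ccccc1 | intermediate
9 | 5,5'-(tridecane-1,13-diyl)bis(2-methylbenzene-1,3-diol) | Cc1c(O)cc(CCCCCCCCCCCCCc2cc(O)c(C)c(O)c2)cc1O | intermediate
10 | 5-[13-(3-hydroxy-5-methoxy-4-methylphenyl)tridecyl]-2-methylbenzene-1,3-diol | COc1cc(CCCCCCCCCCCCCc2cc(O)c(C)c(O)c2)cc(O)c1C | intermediate
11 | 2-hydroxy-6-[13-(5-methoxy-4-methyl-3,6-dioxocyclohexa-1,4-dien-1-yl)tridecyl]-3-methylcyclohexa-2,5-diene-1,4-dione | COC1=C(C)C(=O)C=C(CCCCCCCCCCCCCC2=CC(=O)C(C)=C(O)C2=O)C1=O | intermediate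
12 | 3-[13-(2,3,5,6-tetraacetoxy-4-methylphenyl)tridecyl]-5-methoxy-6-methylbenzene-1,2,4-triyl triacetate | COc1c(C)c(OC(C)=O)c(OC(C)=O)c(CCCCCCCCCCCCCc2c(OC(C)=O)c(OC(C)=O)c(C)c(OC(C)=O)c2OC(C)=O)c1OC(C)=O | intermediate
13 | 3-methyl-6-[13-(2,3,6-trihydroxy-5-methoxy-4-methylphenyl)tridecyl]benzene-1,2,4,5-tetrol | COc1c(C)c(O)c(O)c(CCCCCCCCCCCCCc2c(O)c(O)c(C)c(O)c2O)c1O | intermediate
14 | 2,5-dihydroxy-3-methyl-6-[13-(2-hydroxy-5-methoxy-4-methyl-3,6-dioxocyclohexa-1,4-dien-1-yl)tridecyl]cyclohexa-2,5-diene-1,4-dione | COC1=C(C)C(=O)C(O)=C(CCCCCCCCCCCCCC2=C(O)C(=O)C(C)=C(O)C2=O)C1=O | target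

**Count and risks**

Total step count: 10. Longest linear sequence: 9 steps (1 → 3 → 4 → 5 → 8 → 9 → 10 → 11 → 12 → 14); the di-Grignard branch adds one step before the convergence in step 5.

Steps most likely to fail:

Step 5. The coupling may be eroded by Wurtz-type homocoupling after bromine–magnesium exchange, by incomplete reaction at the second terminus, or by chain-doubled di-Grignard carried over from step 4. The fallback makes the same two bonds between the benzylic carbons and the chain as alkenes by a double Wittig olefination. It sets out from alcohol 4 and dibromide 6. Alcohol 4 would be oxidised with MnO2 in CH2Cl2 to 3,5-bis(benzyloxy)-4-methylbenzaldehyde F1. Dibromide 6 would be heated with PPh3 in MeCN to give undecane-1,11-diylbis(triphenylphosphonium) dibromide F2. The bis-ylide from F2 and KOtBu in THF would be condensed with two equivalents of F1 to give 1,13-bis[3,5-bis(benzyloxy)-4-methylphenyl]trideca-1,12-diene F3 as a mixture of alkene isomers. Hydrogenation over Pd/C in EtOAc/MeOH would then saturate both alkenes and remove the four benzyl groups in one operation. The route is rejoined at tetraphenol 9, with 8 bypassed.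

Step 9. Conjugate addition of acetate may stall at the hindered last ring position of one or both trisubstituted quinones, or the acid may strip the methoxyl of ring A. The fallback installs the missing oxygen by epoxidation and isomerisation, and sets out from bis-quinone 11. Nucleophilic epoxidation with NaBO3·4H2O in aqueous THF at 0 °C is the reaction that converts 2-hydroxy-3-methylbenzoquinone into its 5,6-epoxide. It should epoxidise the one non-oxygenated enone double bond of each ring to give 3-hydroxy-1-[13-(3-methoxy-4-methyl-2,5-dioxo-7-oxabicyclo[4.1.0]hept-3-en-1-yl)tridecyl]-4-methyl-7-oxabicyclo[4.1.0]hept-3-ene-2,5-dione F4 as a mixture of stereoisomers. Brief treatment with cold concentrated H2SO4 should isomerise each epoxy-dione to the hydroxyquinone, as in the classical conversion of 2-methylnaphthoquinone oxide to its 3-hydroxy derivative. The route comes back directly at target 14, with 12 and 13 bypassed.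

Step 7. Over-methylation and poor chromatographic resolution among the partly methylated phenols may leave too little pure mono-ether per pass. The fallback reaches 10 from the fully methylated side, where the selectivity problem is reduced to two equivalent sites, and sets out from tetraphenol 9. Exhaustive methylation (excess MeI, K2CO3, DMF) would give 1,13-bis(3,5-dimethoxy-4-methylphenyl)tridecane F5. NaSEt in DMF at 140 °C should remove exactly one methyl per ring, because the phenoxide formed deactivates the second methoxyl of the same ring, giving 1,13-bis(3-hydroxy-5-methoxy-4-methylphenyl)tridecane F6. One further O-demethylation with limiting BBr3 in CH2Cl2 (−78 °C to 0 °C) is then shared between only two equivalent methoxyls and returns the route at mono-ether 10. Unreacted F6 would be resubmitted, and over-demethylated material is 9 itself and re-enters the route.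

**Further compounds**

F1 | step 5 | 3,5-bis(benzyloxy)-4-methylbenzaldehyde | Cc1c(OCc2ccccc2)cc(C=O)cc1OCc1ccccc1
F2 | step 5 | undecane-1,11-diylbis(triphenylphosphonium) dibromide | [Br-].[Br-].c1ccccc1[P+](c1ccccc1)(c1ccccc1)CCCCCCCCCCC[P+](c1ccccc1)(c1ccccc1)c1ccccc1
F3 | step 5 | 1,13-bis[3,5-bis(benzyloxy)-4-methylphenyl]trideca-1,12-diene (mixture of alkene isomers) | Cc1c(OCc2ccccc2)cc(C=CCCCCCCCCCC=Cc2cc(OCc3ccccc3)c(C)c(OCc3ccccc3)c2)cc1OCc1ccccc1
F4 | step 9 | 3-hydroxy-1-[13-(3-methoxy-4-methyl-2,5-dioxo-7-oxabicyclo[4.1.0]hept-3-en-1-yl)tridecyl]-4-methyl-7-oxabicyclo[4.1.0]hept-3-ene-2,5-dione (mixture of stereoisomers) | COC1=C(C)C(=O)C2OC2(CCCCCCCCCCCCCC34OC3C(=O)C(C)=C(O)C4=O)C1=O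
F5 | step 7 | 1,13-bis(3,5-dimethoxy-4-methylphenyl)tridecane | COc1cc(CCCCCCCCCCCCCc2cc(OC)c(C)c(OC)c2)cc(OC)c1C
F6 | step 7 | 1,13-bis(3-hydroxy-5-methoxy-4-methylphenyl)tridecane | COc1cc(CCCCCCCCCCCCCc2cc(O)c(C)c(OC)c2)cc(O)c1C
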